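**Retrosynthetic overview**

1. Feature: ring B holds three contiguous stereocentres, C5, the quaternary C10 (C20 methyl) and C9 (C11 side chain), next to C8, which only has to become a methylidene carbon. This is the footprint of a [4+2] addition of a C9=C10 (E)-enal carrying C20 to a C5=C6–C7=C8 1-siloxydiene joined to it through C1–C4.
2. Disconnections: lactone ring (C13=C14) by ring-closing metathesis of an allyl 2-alkylacrylate; C11–C12 by Barbier allylation of the C11 aldehyde; C8=C17 by methylenation of the ketone that comes from the C8 silyl ether; C5–C10 and C8–C9 by the intramolecular Diels–Alder reaction.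
3. Ring order: ring A (tether ring) and ring B (cycloaddition ring) close together in step 12; the butenolide ring closes last (step 23).
4. The triene comes from geranyl acetate (C1–C3, C9–C11, C20). An Evans aldol sets C3, a Fráter–Seebach methylation sets the quaternary C4, cross-metathesis with crotonaldehyde and dienol silylation give the C5–C8 siloxydiene, and MnO2 unmasks the enal.
5. During the cycloaddition C19 is the methyl ester and O3 the acetate; the 3,19-acetonide is put on after ring closure and carried to the end.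

Key step: step 12

Remark 1: labdane numbering is used for every intermediate (ring A = C1–C5, C10; ring B = C5–C10; C11 on C9; C17 on C8; C18 and C19 on C4; C20 on C10).

Remark 2: an isopropylidene acetal across O3/O19 is not used in the cycloaddition. It can sit as a chair on the forming ring A only with C3–O axial and C19 equatorial, which is the wrong diene face; the wanted chair would put the C2 tether carbon axial on the dioxane, syn to a ketal methyl. C4 is built by enolate alkylation because organoaluminium reagents open 2,3-epoxy alcohols at the carbon remote from the carbinol.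

**Route**

Step 1
Reactants: 1 geranyl acetate
Product: 2 6,7-epoxygeranyl acetate (racemic at the epoxide)
Conditions: mCPBA, NaHCO3, CH2Cl2, 0 °C
Reagents that add atoms: 3-chloroperoxybenzoic acid, OOC(=O)c1cccc(Cl)c1
Why: Prilezhaev epoxidation, in which the electron-rich 6,7-alkene should react ahead of the 2,3-alkene that is deactivated by the allylic acetate; the epoxide stereocentre is destroyed in step 2.

Step 2
Reactants: 2 6,7-epoxygeranyl acetate
Product: 4 (2E)-3-methyl-6-oxohex-2-en-1-yl acetate, via (2E)-6,7-dihydroxy-3,7-dimethyloct-2-en-1-yl acetate 3 (not isolated)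
Conditions: HIO4·2H2O, THF/H2O, 0 °C
Reagents that add atoms: none
Why: Periodic acid should open the epoxide with water at the tertiary carbon and cleave the resulting glycol (Malaprade cleavage) to acetone and the C3 aldehyde, whose oxygen is the former epoxide oxygen.

Step 3
Reactants: 5 (S)-4-benzyloxazolidin-2-one; 6 pent-4-enoyl chloride
Product: 8 (S)-4-benzyl-3-(pent-4-enoyl)oxazolidin-2-one, via N-lithio (S)-4-benzyloxazolidin-2-one 7 (not isolated)
Conditions: n-BuLi, THF, −78 °C; then 6, −78 → 0 °C
Reagents that add atoms: none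
Why: N-Acylation of the lithiated Evans auxiliary by the acid chloride, with no stereocentre touched.

Step 4
Reactants: 8 (S)-4-benzyl-3-(pent-4-enoyl)oxazolidin-2-one; 4 (2E)-3-methyl-6-oxohex-2-en-1-yl acetate
Product: 10 (4S)-4-benzyl-3-[(2S,3R,6E)-8-acetoxy-3-hydroxy-6-methyl-2-(prop-2-en-1-yl)oct-6-enoyl]oxazolidin-2-one, via dibutylboron Z-enolate 9 (not isolated)
Conditions: Bu2BOTf, i-Pr2NEt, CH2Cl2, −78 → 0 °C; 4, −78 → 0 °C; then pH 7 buffer, MeOH, 30% H2O2, 0 °C
Reagents that add atoms: none
Why: Evans syn-aldol reaction, in which the (Z)-boron enolate adds through a Zimmerman–Traxler chair on the face away from the benzyl group and so sets C3 as R (the C4–H centre formed here is erased in step 6).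

Step 5
Reactants: 10 Evans aldol adduct
Product: 11 methyl (2S,3R,6E)-3,8-dihydroxy-6-methyl-2-(prop-2-en-1-yl)oct-6-enoate
Conditions: NaOMe (cat.), MeOH, 0 °C
Reagents that add atoms: methanol, CO
Why: Methoxide-catalysed transesterification at the exocyclic imide carbonyl should free the auxiliary as the methyl ester forms, and the same medium removes the primary acetate.

Step 6
Reactants: 11 methyl (2S,3R,6E)-3,8-dihydroxy-6-methyl-2-(prop-2-en-1-yl)oct-6-enoate
Product: 13 methyl (2S,3R,6E)-3,8-dihydroxy-2,6-dimethyl-2-(prop-2-en-1-yl)oct-6-enoate, via trilithio alkoxide enolate 12 (not isolated)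
Conditions: LDA (3.5 equiv), THF, −78 → −20 °C; MeI, −78 → −10 °C
Reagents that add atoms: iodomethane, CI
Why: Fráter–Seebach alkylation, in which the chelated lithium alkoxide–enolate is methylated on the face anti to the C2 side chain on C3, so that C18 enters trans to C2 on the chelate ring and the quaternary C4 is set; the remote primary lithium alkoxide should not be alkylated at this temperature.

Step 7
Reactants: 13 methyl (2S,3R,6E)-3,8-dihydroxy-2,6-dimethyl-2-(prop-2-en-1-yl)oct-6-enoate
Product: 14 methyl (2S,3R,6E)-3,8-diacetoxy-2,6-dimethyl-2-(prop-2-en-1-yl)oct-6-enoate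
Conditions: Ac2O, DMAP (cat.), pyridine, CH2Cl2, rt
Reagents that add atoms: acetic anhydride, CC(=O)OC(C)=O
Why: DMAP-catalysed acetylation of both hydroxyls, which masks the allylic alcohol and puts a small equatorial-seeking group on O3.

Step 8
Reactants: 14 diacetate; 15 (E)-crotonaldehyde
Product: 16 methyl (2S,3R,6E)-3,8-diacetoxy-2,6-dimethyl-2-[(2E)-4-oxobut-2-en-1-yl]oct-6-enoate
Conditions: second-generation Hoveyda–Grubbs catalyst RuCl2(H2IMes)(=CH-C6H4-2-OiPr) (cat.), CH2Cl2, 40 °C
Reagents that add atoms: none
Why: Olefin cross-metathesis of the monosubstituted allyl alkene with crotonaldehyde should give the (E)-enal, while the trisubstituted C9=C10 alkene stays out of the catalytic cycle.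

Step 9
Reactants: 16 C8 enal
Product: 17 methyl (2S,3R,6E)-3,8-diacetoxy-2-[(1E,3E)-4-(tert-butyldimethylsilyloxy)buta-1,3-dien-1-yl]-2,6-dimethyloct-6-enoate
Conditions: TBSOTf, Et3N, CH2Cl2, −78 → 0 °C
Reagents that add atoms: tert-butyldimethylsilyl triflate, CC(C)(C)[Si](C)(C)OS(=O)(=O)C(F)(F)F
Why: O-Silylation of the enal followed by γ-deprotonation at C5 (silyl dienol ether formation) should give the 1-siloxydiene, the s-trans enal leading to the (E)-enol ether and the quaternary C4 forcing C5=C6 to be E; the quaternary ester cannot enolise.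

Step 10
Reactants: 17 silyl dienol ether diacetate
Product: 18 methyl (2S,3R,6E)-3-acetoxy-2-[(1E,3E)-4-(tert-butyldimethylsilyloxy)buta-1,3-dien-1-yl]-8-hydroxy-2,6-dimethyloct-6-enoate
Conditions: K2CO3 (cat.), MeOH, 0 °C
Reagents that add atoms: none
Why: Base-catalysed methanolysis (Zemplén type) should remove the unhindered primary allylic acetate well before the secondary acetate beside the quaternary C4, and the short cold exposure should spare the hindered silyl enol ether and the quaternary methyl ester.

Step 11
Reactants: 18 allylic alcohol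
Product: 19 methyl (2S,3R,6E)-3-acetoxy-2-[(1E,3E)-4-(tert-butyldimethylsilyloxy)buta-1,3-dien-1-yl]-2,6-dimethyl-8-oxooct-6-enoate
Conditions: MnO2, CH2Cl2, rt
Reagents that add atoms: none
Why: MnO2 oxidises only the allylic alcohol, to the (E)-enal, under neutral conditions that leave the silyl dienol ether intact.

Step 12
Reactants: 19 (E)-enal (E,E)-siloxydiene triene
Product: 20 methyl (3R,4S,5S,8R,9S,10R)-3-acetoxy-8-(tert-butyldimethylsilyloxy)-11-oxo-12,13,14,15,16,17-hexanorlabd-6-en-19-oate
Conditions: Me2AlCl (1.2 equiv), CH2Cl2, −78 → −30 °C; then Et3N, aq. NaHCO3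
Reagents that add atoms: none
Why: Me2AlCl binds the aldehyde oxygen and lowers the enal LUMO, so that a concerted but asynchronous [4+2] (a Lewis-acid-promoted type 1 intramolecular Diels–Alder reaction of a 1,7,9-decatriene, as known for trienals that give trans-octalins) joins the nucleophilic diene terminus C5 to the β-carbon C10 slightly ahead of C8–C9. Ring B is the six-membered cycloaddition ring made by both new σ-bonds, and ring A closes at the same time as the fused six-membered tether ring (C10, C1–C5). The endo position of the complexed formyl group puts the tether anti on the (E)-dienophile and so gives the trans ring fusion at C5/C10; the (E)-enal geometry fixes C11 cis to C20 at C9, and endo addition to the (E)-enol ether places the C8 silyl ether cis to C11. The diene face is chosen by the chair of the forming ring A, in which the C3 acetate is equatorial and the flat C19 ester takes the axial site beside the incoming C20 methyl, whereas the other face needs an axial acetate and a C18/C20 methyl–methyl 1,3-diaxial contact. The step needs endo selectivity, secured by the Lewis acid and the (E,E)-diene, and facial selectivity, secured by the C3/C4 substituents.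

Step 13
Reactants: 20 Diels–Alder adduct
Product: 21 (3R,4R,5S,8R,9R,10R)-8-(tert-butyldimethylsilyloxy)-12,13,14,15,16,17-hexanorlabd-6-ene-3,11,19-triol
Conditions: LiAlH4, THF, 0 °C → rt
Reagents that add atoms: none
Why: Hydride reduction takes the aldehyde and the hindered C19 ester to primary alcohols and cleaves the acetate, which also removes the elimination-prone β-silyloxy aldehyde at once; silyl ether and alkene are inert.

Step 14
Reactants: 21 triol
Product: 22 (3R,4R,5S,8R,9R,10R)-8-(tert-butyldimethylsilyloxy)-3,19-(isopropylidenedioxy)-12,13,14,15,16,17-hexanorlabd-6-en-11-ol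
Conditions: Me2C(OMe)2, PPTS (cat.), CH2Cl2, rt; then MeOH, 0 °C
Reagents that add atoms: 2,2-dimethoxypropane, COC(C)(C)OC
Why: Acid-catalysed transketalisation should close the six-membered isopropylidene acetal on the 1,3-diol O3/O19, while the lone C11 alcohol cannot form a cyclic acetal and is set free again when its mixed ketal is methanolysed.

Step 15
Reactants: 22 acetonide alkene
Product: 23 (3R,4R,5S,8R,9R,10R)-8-(tert-butyldimethylsilyloxy)-3,19-(isopropylidenedioxy)-12,13,14,15,16,17-hexanorlabdan-11-ol
Conditions: H2 (1 atm), 5% Pt/C, EtOAc, rt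
Reagents that add atoms: none
Why: Heterogeneous catalytic hydrogenation of the only alkene, the cis-disubstituted C6=C7 bond, with no new stereocentre; it is done before any other alkene is brought in.

Step 16
Reactants: 23 saturated primary alcohol
Product: 24 (3R,4R,5S,8R,9S,10R)-8-(tert-butyldimethylsilyloxy)-3,19-(isopropylidenedioxy)-12,13,14,15,16,17-hexanorlabdan-11-al
Conditions: Dess–Martin periodinane, NaHCO3, CH2Cl2, 0 °C → rt
Reagents that add atoms: none
Why: Dess–Martin oxidation under buffered, non-basic conditions should give the aldehyde without epimerising C9 or eliminating the β-silyloxy group.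

Step 17
Reactants: 25 2-(bromomethyl)acrylic acid; 26 allyl alcohol
Product: 27 allyl 2-(bromomethyl)acrylate
Conditions: p-TsOH·H2O (cat.), toluene, reflux (Dean–Stark)
Reagents that add atoms: none
Why: Fischer esterification, with acid catalysis chosen so that no nucleophilic base can displace the allylic bromide.

Step 18
Reactants: 24 C11 aldehyde; 27 allyl 2-(bromomethyl)acrylate
Product: 29 allyl 4-hydroxy-2-methylidenebutanoate adduct of aldehyde 24 (C11–OH; 3R,4R,5S,8R,9R,10R,11R), via 2-(allyloxycarbonyl)allylindium dibromide 28 (not isolated)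
Conditions: In powder, THF/H2O, rt
Reagents that add atoms: none
Why: Indium-mediated Barbier allylation with a 2-(alkoxycarbonyl)allyl reagent, in which Felkin–Anh addition anti to the quaternary C10 and past H9 should set C11 as R; the hindered γ-hydroxy ester should stay open under these neutral conditions.

Step 19
Reactants: 29 C11 alcohol
Product: 30 O11-(1-ethoxyethyl) ether of 29 (both acetal epimers)
Conditions: ethyl vinyl ether, PPTS (cat.), CH2Cl2, 0 °C → rt
Reagents that add atoms: ethyl vinyl ether, C=COCC
Why: Acid-catalysed addition of the alcohol to the vinyl ether gives an acetal that is stable to fluoride, oxidation, titanium carbenes and ruthenium carbenes and leaves with the acetonide in the last step.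

Step 20
Reactants: 30 C8 silyl ether
Product: 31 C8 alcohol (3R,4R,5S,8R,9S,10R,11R)
Conditions: TBAF, AcOH, THF, rt → 45 °C
Reagents that add atoms: none
Why: Fluoride cleaves the Si–O bond of the TBS ether, and acetic acid buffers the medium so that the allyl ester and both acetals should survive.

Step 21
Reactants: 31 C8 alcohol
Product: 32 C8 ketone (3R,4R,5S,9R,10R,11R)
Conditions: Dess–Martin periodinane, pyridine, CH2Cl2, rt
Reagents that add atoms: none
Why: Dess–Martin oxidation of the axial secondary alcohol under neutral conditions avoids β-elimination of the C11 alkoxy group, and C9 keeps its equatorial side chain.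

Step 22
Reactants: 32 C8 ketone
Product: 33 8(17)-methylidene compound (3R,4R,5S,9R,10R,11R)
Conditions: Cp2TiMe2, toluene/THF, 70 °C, dark
Reagents that add atoms: dimethyltitanocene, C[Ti](C)(C1C=CC=C1)C1C=CC=C1
Why: Petasis methylenation, in which thermally generated Cp2Ti=CH2 olefinates the ketone through an oxatitanacyclobutane under non-basic conditions and should do so faster than it attacks the conjugated, α-branched ester.

Step 23
Reactants: 33 allyl acrylate diene
Product: 34 11-O-(1-ethoxyethyl)-3,19-O-isopropylidene-14-deoxy-11-hydroxyandrographolide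
Conditions: second-generation Grubbs catalyst RuCl2(=CHPh)(H2IMes)(PCy3) (cat.), toluene, 80 °C
Reagents that add atoms: none
Why: Ring-closing metathesis between the allyl ester alkene and the 1,1-disubstituted acrylate alkene closes the five-membered butenolide (C13=C14) with loss of ethylene, while the hindered exocyclic C8=C17 alkene could only form a nine-membered ring and should stay out.

Step 24
Reactants: 34 protected butenolide
Product: 35 14-deoxy-11-hydroxyandrographolide
Conditions: AcOH/THF/H2O (3:1:1), 40 °C
Reagents that add atoms: none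
Why: Mild aqueous acid hydrolyses both acetals (1-ethoxyethyl ether and isopropylidene acetal) and should not isomerise the exocyclic alkene or the butenolide.

**Compound list**

1 | geranyl acetate | CC(C)=CCC/C(C)=C/COC(C)=O | starting material
2 | 6,7-epoxygeranyl acetate (racemic epoxide) | CC1(C)OC1CC/C(C)=C/COC(C)=O | intermediate
3 | (2E)-6,7-dihydroxy-3,7-dimethyloct-2-en-1-yl acetate (not isolated) | CC(C)(O)C(O)CC/C(C)=C/COC(C)=O | intermediate
4 | (2E)-3-methyl-6-oxohex-2-en-1-yl acetate | O=CCC/C(C)=C/COC(C)=O | intermediate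
5 | (S)-4-benzyloxazolidin-2-one | O=C1OC[C@H](Cc2ccccc2)N1 | starting material
6 | pent-4-enoyl chloride | C=CCCC(Cl)=O | starting material
7 | N-lithio (S)-4-benzyloxazolidin-2-one (not isolated) | O=C1OC[C@H](Cc2ccccc2)N1[Li] | intermediate
8 | (S)-4-benzyl-3-(pent-4-enoyl)oxazolidin-2-one | C=CCCC(=O)N1[C@@H](Cc2ccccc2)COC1=O | intermediate
9 | dibutylboron (Z)-enolate of 8 (not isolated) | C=CC/C=C(\OB(CCCC)CCCC)N1[C@@H](Cc2ccccc2)COC1=O | intermediate
10 | (4S)-4-benzyl-3-[(2S,3R,6E)-8-acetoxy-3-hydroxy-6-methyl-2-(prop-2-en-1-yl)oct-6-enoyl]oxazolidin-2-one | CC(=O)OC/C=C(C)/CC[C@@H](O)[C@H](CC=C)C(=O)N1[C@@H](Cc2ccccc2)COC1=O | intermediate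
11 | methyl (2S,3R,6E)-3,8-dihydroxy-6-methyl-2-(prop-2-en-1-yl)oct-6-enoate | OC/C=C(C)/CC[C@@H](O)[C@H](CC=C)C(=O)OC | intermediate
12 | trilithio alkoxide enolate of 11 (not isolated) | [Li]OC/C=C(C)/CC[C@@H](O[Li])C(CC=C)=C(OC)O[Li] | intermediate
13 | methyl (2S,3R,6E)-3,8-dihydroxy-2,6-dimethyl-2-(prop-2-en-1-yl)oct-6-enoate | OC/C=C(C)/CC[C@@H](O)[C@@](C)(C(=O)OC)CC=C | intermediate
14 | methyl (2S,3R,6E)-3,8-diacetoxy-2,6-dimethyl-2-(prop-2-en-1-yl)oct-6-enoate | CC(=O)OC/C=C(C)/CC[C@@H](OC(C)=O)[C@@](C)(C(=O)OC)CC=C | intermediate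
15 | (E)-crotonaldehyde | C/C=C/C=O | starting material
16 | methyl (2S,3R,6E)-3,8-diacetoxy-2,6-dimethyl-2-[(2E)-4-oxobut-2-en-1-yl]oct-6-enoate | CC(=O)OC/C=C(C)/CC[C@@H](OC(C)=O)[C@@](C)(C(=O)OC)C/C=C/C=O | intermediate
17 | methyl (2S,3R,6E)-3,8-diacetoxy-2-[(1E,3E)-4-(tert-butyldimethylsilyloxy)buta-1,3-dien-1-yl]-2,6-dimethyloct-6-enoate | CC(=O)OC/C=C(C)/CC[C@@H](OC(C)=O)[C@@](C)(C(=O)OC)/C=C/C=C/O[Si](C)(C)C(C)(C)C | intermediate
18 | methyl (2S,3R,6E)-3-acetoxy-2-[(1E,3E)-4-(tert-butyldimethylsilyloxy)buta-1,3-dien-1-yl]-8-hydroxy-2,6-dimethyloct-6-enoate | OC/C=C(C)/CC[C@@H](OC(C)=O)[C@@](C)(C(=O)OC)/C=C/C=C/O[Si](C)(C)C(C)(C)C | intermediate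
19 | cycloaddition precursor: methyl (2S,3R,6E)-3-acetoxy-2-[(1E,3E)-4-(tert-butyldimethylsilyloxy)buta-1,3-dien-1-yl]-2,6-dimethyl-8-oxooct-6-enoate | O=C/C=C(C)/CC[C@@H](OC(C)=O)[C@@](C)(C(=O)OC)/C=C/C=C/O[Si](C)(C)C(C)(C)C | intermediate
20 | cycloadduct: methyl (3R,4S,5S,8R,9S,10R)-3-acetoxy-8-(tert-butyldimethylsilyloxy)-11-oxo-12,13,14,15,16,17-hexanorlabd-6-en-19-oate (trans-fused; C20, C19, C11, O3 and O8 on one face) | O=C[C@@H]1[C@H](O[Si](C)(C)C(C)(C)C)C=C[C@@H]2[C@](C)(C(=O)OC)[C@H](OC(C)=O)CC[C@@]12C | intermediate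
21 | (3R,4R,5S,8R,9R,10R)-8-(tert-butyldimethylsilyloxy)-12,13,14,15,16,17-hexanorlabd-6-ene-3,11,19-triol | OC[C@@H]1[C@H](O[Si](C)(C)C(C)(C)C)C=C[C@@H]2[C@](C)(CO)[C@H](O)CC[C@@]12C | intermediate
22 | 3,19-O-isopropylidene acetal of 21 (free 11-OH) | OC[C@@H]1[C@H](O[Si](C)(C)C(C)(C)C)C=C[C@@H]2[C@](C)(COC(C)(C)O3)[C@H]3CC[C@@]12C | intermediate
23 | 6,7-dihydro derivative of 22 | OC[C@@H]1[C@H](O[Si](C)(C)C(C)(C)C)CC[C@@H]2[C@](C)(COC(C)(C)O3)[C@H]3CC[C@@]12C | intermediate
24 | (3R,4R,5S,8R,9S,10R)-8-(tert-butyldimethylsilyloxy)-3,19-(isopropylidenedioxy)-12,13,14,15,16,17-hexanorlabdan-11-al | O=C[C@@H]1[C@H](O[Si](C)(C)C(C)(C)C)CC[C@@H]2[C@](C)(COC(C)(C)O3)[C@H]3CC[C@@]12C | intermediate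
25 | 2-(bromomethyl)acrylic acid | OC(=O)C(=C)CBr | starting material
26 | allyl alcohol | C=CCO | starting material
27 | allyl 2-(bromomethyl)acrylate | C=CCOC(=O)C(=C)CBr | intermediate
28 | 2-(allyloxycarbonyl)allylindium dibromide (not isolated) | C=CCOC(=O)C(=C)C[In](Br)Br | intermediate
29 | Barbier adduct: C9–C11H(OH)–C12H2–C13(=CH2)–C16(=O)O-allyl on the decalin of 24; (3R,4R,5S,8R,9R,10R,11R) | C=CCOC(=O)C(=C)C[C@@H](O)[C@@H]1[C@H](O[Si](C)(C)C(C)(C)C)CC[C@@H]2[C@](C)(COC(C)(C)O3)[C@H]3CC[C@@]12C | intermediate
30 | O11-(1-ethoxyethyl) ether of 29 (acetal carbon as both epimers) | C=CCOC(=O)C(=C)C[C@@H](OC(C)OCC)[C@@H]1[C@H](O[Si](C)(C)C(C)(C)C)CC[C@@H]2[C@](C)(COC(C)(C)O3)[C@H]3CC[C@@]12C | intermediate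
31 | C8 alcohol (8α-OH, axial) | C=CCOC(=O)C(=C)C[C@@H](OC(C)OCC)[C@@H]1[C@H](O)CC[C@@H]2[C@](C)(COC(C)(C)O3)[C@H]3CC[C@@]12C | intermediate
32 | C8 ketone | C=CCOC(=O)C(=C)C[C@@H](OC(C)OCC)[C@@H]1C(=O)CC[C@@H]2[C@](C)(COC(C)(C)O3)[C@H]3CC[C@@]12C | intermediate
33 | 8(17)-methylidene allyl acrylate | C=CCOC(=O)C(=C)C[C@@H](OC(C)OCC)[C@@H]1C(=C)CC[C@@H]2[C@](C)(COC(C)(C)O3)[C@H]3CC[C@@]12C | intermediate
34 | 11-O-(1-ethoxyethyl)-3,19-O-isopropylidene-14-deoxy-11-hydroxyandrographolide | O=C1OCC=C1C[C@@H](OC(C)OCC)[C@@H]1C(=C)CC[C@@H]2[C@](C)(COC(C)(C)O3)[C@H]3CC[C@@]12C | intermediate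
35 | 14-deoxy-11-hydroxyandrographolide (3R,4R,5S,9R,10R,11R) | O=C1OCC=C1C[C@@H](O)[C@@H]1C(=C)CC[C@@H]2[C@](C)(CO)[C@H](O)CC[C@@]12C | target

**Step count and risks**

Total step count: 24. Longest linear sequence: 22 steps (steps 1, 2, 4–16 and 18–24; steps 3 and 17 make side components).

The three steps most likely to fail:

1. Step 12 (key cycloaddition). The aluminium Lewis acid may strip or protonate the silyl dienol ether, or the addition may go stepwise and stop after the C5–C10 bond (Mukaiyama–Michael). The C3/C4 substituents may also discriminate the two diene faces too weakly. The fallback sets out from allylic alcohol 18. Tandem MnO2 oxidation and carbene-catalysed oxidative esterification (MnO2, 1,4-dimethyl-1,2,4-triazolium iodide, DBU, MeOH, CH2Cl2) would give the methyl (2E)-enoate triene F1, which needs no Lewis acid. Heating in toluene (150 °C, sealed tube, BHT) would bring about a purely thermal type 1 intramolecular Diels–Alder reaction to the C11 methyl ester cycloadduct F2. LiAlH4 in THF would then reduce both esters and the acetate, and the fallback comes back to the route at triol 21.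

2. Step 18 (Barbier allylation). Facial discrimination at the aldehyde may be poor, because the Felkin–Anh preference is opposed by dipole repulsion between the carbonyl group and the axial C8 silyl ether; the γ-hydroxy ester may also lactonise onto O11. The fallback sets out from 29 obtained as a C11 epimer mixture. Dess–Martin oxidation would give the C11 ketone F3. Reagent-controlled Corey–Bakshi–Shibata reduction ((S)-2-methyl-CBS-oxazaborolidine, catecholborane, toluene, −78 °C, with C9 as the large and C12 as the small ketone substituent) should deliver the 11R alcohol, and the fallback comes back at 29.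

3. Step 22 (methylenation). Olefination of the hindered C8 ketone may be sluggish, the titanium carbene may also methylenate the ester carbonyl, and prolonged heating may cause β-elimination of the C11 acetal. The fallback sets out from ketone 32. Me3SiCH2Li/CeCl3 (THF, −78 °C) would add to the ketone alone to give the β-hydroxysilane F4 (the C8 configuration is lost again). KHMDS (THF, 0 °C) would then trigger the Peterson syn-elimination, and the fallback comes back at 33.

**Further compounds**

F1 | step 12 | methyl (2E)-enoate analogue of 19 (C11 as CO2Me) | COC(=O)/C=C(C)/CC[C@@H](OC(C)=O)[C@@](C)(C(=O)OC)/C=C/C=C/O[Si](C)(C)C(C)(C)C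
F2 | step 12 | C11 methyl ester analogue of cycloadduct 20 | COC(=O)[C@@H]1[C@H](O[Si](C)(C)C(C)(C)C)C=C[C@@H]2[C@](C)(C(=O)OC)[C@H](OC(C)=O)CC[C@@]12C
F3 | step 18 | C11 ketone from 29 | C=CCOC(=O)C(=C)CC(=O)[C@@H]1[C@H](O[Si](C)(C)C(C)(C)C)CC[C@@H]2[C@](C)(COC(C)(C)O3)[C@H]3CC[C@@]12C
F4 | step 22 | C8 β-hydroxysilane (8-hydroxy-8-(trimethylsilylmethyl)) from 32 | C=CCOC(=O)C(=C)C[C@@H](OC(C)OCC)[C@@H]1[C@@](O)(C[Si](C)(C)C)CC[C@@H]2[C@](C)(COC(C)(C)O3)[C@H]3CC[C@@]12C
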